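**Retrosynthetic overview** (disconnections listed in the order the bonds are made; side chain numbered C1 to C17 from the ring)
1. C15–C16 (key bond): the carbinol carbon C15, normally an electrophile, is used as a chiral α-oxy carbanion. Octenol 1 gives carbamate 2, whose sparteine-bound lithio derivative 3 is ethylated by ethyl triflate to 4; carbamate removal gives alcohol 5. This one event makes the bond and sets C15.
2. C1–C2 (benzylic sp3–sp3): bromooctene 6 and benzyl bromide 7 are joined through Grignard reagent 8 to give aryl nonene 9.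
3. C8=C9 (Z): Z-selective cross-metathesis of the terminal alkenes 5 and 9 gives 10; O-demethylation then gives the target 11.
4. Rings: none is formed; the only ring (the resorcinol ring) is bought as its dimethyl ether in 7.

Assumption: the SMILES is read as 5-[(8Z,15S)-15-hydroxyheptadec-8-en-1-yl]benzene-1,3-diol (C15 is S, C8=C9 is Z).

**Step 1**
Reactants: 1 oct-7-en-1-ol
Product: 2 oct-7-en-1-yl N,N-diisopropylcarbamate
Conditions: i-Pr2NC(O)Cl (1.2 equiv), Et3N (1.5 equiv), CH2Cl2, reflux, 24 h
Reagents that add atoms: N,N-diisopropylcarbamoyl chloride, CC(C)N(C(C)C)C(Cl)=O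
Why: O-carbamoylation of a primary alcohol (acyl substitution) installs the hindered carbamate that resists attack by s-BuLi and directs the α-lithiation of step 2.

**Step 2**
Reactants: 2 oct-7-en-1-yl N,N-diisopropylcarbamate
Product: 5 (S)-dec-9-en-3-ol, via lithio carbamate 3 (not isolated), via ethylated carbamate 4 (not isolated)
Conditions: s-BuLi (1.3 equiv), (−)-sparteine (1.3 equiv), Et2O, −78 °C, 5 h; EtOTf (2.5 equiv), −78 °C, 2 h, then rt; LiAlH4 (1 M in Et2O, 4 equiv), 0 °C (also destroys excess EtOTf), then THF, reflux, 16 h; H2O quench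
Reagents that add atoms: ethyl trifluoromethanesulfonate (EtOTf), CCOS(=O)(=O)C(F)(F)F
Why: Proposed new method: Hoppe sparteine-mediated asymmetric deprotonation (carbamate-directed removal of the pro-S α-hydrogen by s-BuLi/(−)-sparteine) gives the configurationally stable, dipole-stabilised (S)-α-oxy carbanion 3, a hydroxyalkyl-anion (d1) synthon that makes the normally electrophilic carbinol carbon nucleophilic; its covalent sp3 C–Li bond should be ethylated with retention (SE2ret) by the hard, very reactive ethyl triflate, setting C15 as S in the C15–C16 bond-forming event (expected er at least 95:5, checked on 5), and LiAlH4 then cleaves the carbamate in the same flask without touching the stereocentre; the closest known reaction type is the Hoppe methylation of sparteine-complexed lithiated alkyl carbamates with MeI (retention) followed by LiAlH4 decarbamoylation, and the triflate is chosen because higher alkyl iodides react too slowly at −78 °C.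

**Step 3**
Reactants: 6 8-bromooct-1-ene; 7 3,5-dimethoxybenzyl bromide (1-(bromomethyl)-3,5-dimethoxybenzene)
Product: 9 1,3-dimethoxy-5-(non-8-en-1-yl)benzene, via octenyl Grignard 8 (not isolated)
Conditions: 6, Mg, THF, 40 °C; then slow addition to 7, Li2CuCl4 (3 mol %), THF, −10 °C to rt
Reagents that add atoms: none
Why: Kochi-type copper-catalysed sp3–sp3 cross-coupling of a primary alkyl Grignard reagent with a benzylic bromide, with slow addition to suppress benzyl homocoupling; the terminal alkene and the aryl methyl ethers are inert.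

**Step 4**
Reactants: 5 (S)-dec-9-en-3-ol; 9 1,3-dimethoxy-5-(non-8-en-1-yl)benzene (3 equiv)
Product: 10 (3S,9Z)-17-(3,5-dimethoxyphenyl)heptadec-9-en-3-ol
Conditions: Ru(NO3)(C25H35N2)(=CH-C6H4-2-O-i-Pr) (2 mol %), THF (1 M), 35 °C, static vacuum, 12 h
Reagents that add atoms: none
Why: Z-selective olefin cross-metathesis: the nitrato ruthenium catalyst with a cyclometalated N-adamantyl-N'-(2,6-diisopropylphenyl)imidazolin-2-ylidene (C25H35N2) forces an all-syn metallacyclobutane, so two terminal alkenes give the Z-1,2-disubstituted alkene (expected at least 90% Z) with loss of ethene, while the free hydroxyl and aryl ethers are tolerated and excess 9 limits homodimerisation of 5.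

**Step 5**
Reactants: 10 (3S,9Z)-17-(3,5-dimethoxyphenyl)heptadec-9-en-3-ol
Product: 11 Hansfordiol G, 5-[(8Z,15S)-15-hydroxyheptadec-8-en-1-yl]benzene-1,3-diol
Conditions: MeMgI (8 equiv, Et2O), evaporate Et2O, neat, 160 °C, 30 min, argon; then 1 M HCl, 0 °C
Reagents that add atoms: none
Why: Grignard-melt O-demethylation (Lewis-acid-assisted nucleophilic cleavage of both O–CH3 bonds) runs under non-acidic conditions that leave the remote Z-alkene and the secondary magnesium alkoxide, and hence C15, untouched.

**Compound list**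
1 | oct-7-en-1-ol | C=CCCCCCCO | starting material
2 | oct-7-en-1-yl N,N-diisopropylcarbamate | C=CCCCCCCOC(=O)N(C(C)C)C(C)C | intermediate
3 | (S)-1-lithiooct-7-en-1-yl N,N-diisopropylcarbamate, as its (−)-sparteine complex (ligand not drawn) | [Li][C@@H](CCCCCC=C)OC(=O)N(C(C)C)C(C)C | intermediate (not isolated)
4 | (S)-dec-9-en-3-yl N,N-diisopropylcarbamate | CC[C@H](OC(=O)N(C(C)C)C(C)C)CCCCCC=C | intermediate (not isolated)
5 | (S)-dec-9-en-3-ol | CC[C@H](O)CCCCCC=C | intermediate
6 | 8-bromooct-1-ene | C=CCCCCCCBr | starting material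
7 | 3,5-dimethoxybenzyl bromide | COc1cc(CBr)cc(OC)c1 | starting material
8 | oct-7-en-1-ylmagnesium bromide | C=CCCCCCC[Mg]Br | intermediate (not isolated)
9 | 1,3-dimethoxy-5-(non-8-en-1-yl)benzene | COc1cc(CCCCCCCC=C)cc(OC)c1 | intermediate
10 | (3S,9Z)-17-(3,5-dimethoxyphenyl)heptadec-9-en-3-ol | CC[C@H](O)CCCCC/C=C\CCCCCCCc1cc(OC)cc(OC)c1 | intermediate
11 | Hansfordiol G, 5-[(8Z,15S)-15-hydroxyheptadec-8-en-1-yl]benzene-1,3-diol | CC[C@H](O)CCCCC/C=C\CCCCCCCc1cc(O)cc(O)c1 | target

**Total step count:** 5. **Longest linear sequence:** 4 steps (steps 1, 2, 4, 5; step 3 is the convergent branch).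

**Three steps most likely to fail**

Step 2. The C-ethylation of carbanion 3 may be slow, ethyl triflate may be consumed by sparteine, or the er may erode. The fallback sets out from carbamate 2 and comes back at alcohol 5. Carbamate 2 is lithiated to 3 exactly as before, but 3 is trapped at −78 °C with 2-ethyl-4,4,5,5-tetramethyl-1,3,2-dioxaborolane to give lithium ethyl[(S)-1-(N,N-diisopropylcarbamoyloxy)oct-7-en-1-yl](pinacolato)borate F1. Warming with MgBr2·OEt2 (Et2O, reflux) triggers the stereospecific 1,2-metallate rearrangement: ethyl migrates from boron to carbon with inversion and expels the carbamate, giving (S)-2-(dec-9-en-3-yl)-4,4,5,5-tetramethyl-1,3,2-dioxaborolane F2. Oxidation with NaOH/H2O2 (retention) gives 5 of the same configuration, and no LiAlH4 is needed.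

Step 4. The cross-metathesis may give too low a Z:E ratio or a poor cross/homodimer ratio. The fallback builds the alkene by a Wittig reaction; it sets out from carbamate 4 (here isolated by aqueous work-up of step 2 before LiAlH4 is added) and aryl nonene 9, and comes back at 10. Ozonolysis of 4 (O3, CH2Cl2, −78 °C; PPh3) gives (S)-9-oxononan-3-yl N,N-diisopropylcarbamate F3. Ozonolysis of 9 with 1 equiv O3 and reductive work-up (CH2Cl2/MeOH, −78 °C; NaBH4) gives 8-(3,5-dimethoxyphenyl)octan-1-ol F4; the alkene reacts far faster than the arene. I2/PPh3/imidazole converts F4 into 1-(8-iodooctyl)-3,5-dimethoxybenzene F5, and PPh3 (MeCN, reflux) gives [8-(3,5-dimethoxyphenyl)octyl]triphenylphosphonium iodide F6. NaN(SiMe3)2 (THF, −78 °C) gives [8-(3,5-dimethoxyphenyl)octylidene]triphenylphosphorane F7. Its lithium-free Wittig reaction with F3 gives (3S,9Z)-17-(3,5-dimethoxyphenyl)heptadec-9-en-3-yl N,N-diisopropylcarbamate F8 (expected Z:E at least 95:5). LiAlH4 (THF, reflux) then converts F8 into 10.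

Step 5. The second O-demethylation may stall, or the 160 °C melt may damage the material. The fallback changes the phenol protection before the alkene is made; it sets out from aryl nonene 9 (with alcohol 5) and comes back at target 11. BBr3 (CH2Cl2, −78 to 0 °C) demethylates the simple olefin 9 to 5-(non-8-en-1-yl)benzene-1,3-diol F9. TBSCl/imidazole (DMF) gives 1,3-bis(tert-butyldimethylsilyloxy)-5-(non-8-en-1-yl)benzene F10. Z-selective cross-metathesis of F10 with 5 under the conditions of step 4 gives (3S,9Z)-17-[3,5-bis(tert-butyldimethylsilyloxy)phenyl]heptadec-9-en-3-ol F11. Bu4NF (THF, 0 °C) then gives 11.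

**Further compounds**
F1 | step 2 | lithium ethyl[(S)-1-(N,N-diisopropylcarbamoyloxy)oct-7-en-1-yl](pinacolato)borate | [Li+].CC[B-]1(OC(C)(C)C(C)(C)O1)[C@@H](CCCCCC=C)OC(=O)N(C(C)C)C(C)C
F2 | step 2 | (S)-2-(dec-9-en-3-yl)-4,4,5,5-tetramethyl-1,3,2-dioxaborolane | CC[C@H](B1OC(C)(C)C(C)(C)O1)CCCCCC=C
F3 | step 4 | (S)-9-oxononan-3-yl N,N-diisopropylcarbamate | CC[C@H](OC(=O)N(C(C)C)C(C)C)CCCCCC=O
F4 | step 4 | 8-(3,5-dimethoxyphenyl)octan-1-ol | COc1cc(CCCCCCCCO)cc(OC)c1
F5 | step 4 | 1-(8-iodooctyl)-3,5-dimethoxybenzene | COc1cc(CCCCCCCCI)cc(OC)c1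
F6 | step 4 | [8-(3,5-dimethoxyphenyl)octyl]triphenylphosphonium iodide | COc1cc(CCCCCCCC[P+](c2ccccc2)(c2ccccc2)c2ccccc2)cc(OC)c1.[I-]
F7 | step 4 | [8-(3,5-dimethoxyphenyl)octylidene]triphenylphosphorane | COc1cc(CCCCCCCC=P(c2ccccc2)(c2ccccc2)c2ccccc2)cc(OC)c1
F8 | step 4 | (3S,9Z)-17-(3,5-dimethoxyphenyl)heptadec-9-en-3-yl N,N-diisopropylcarbamate | CC[C@H](OC(=O)N(C(C)C)C(C)C)CCCCC/C=C\CCCCCCCc1cc(OC)cc(OC)c1
F9 | step 5 | 5-(non-8-en-1-yl)benzene-1,3-diol | Oc1cc(CCCCCCCC=C)cc(O)c1
F10 | step 5 | 1,3-bis(tert-butyldimethylsilyloxy)-5-(non-8-en-1-yl)benzene | C=CCCCCCCCc1cc(O[Si](C)(C)C(C)(C)C)cc(O[Si](C)(C)C(C)(C)C)c1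
F11 | step 5 | (3S,9Z)-17-[3,5-bis(tert-butyldimethylsilyloxy)phenyl]heptadec-9-en-3-ol | CC[C@H](O)CCCCC/C=C\CCCCCCCc1cc(O[Si](C)(C)C(C)(C)C)cc(O[Si](C)(C)C(C)(C)C)c1
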